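**Plan**

- Locants used throughout: ring A = C1 (CH2), C2 (CHOH), C3 (CHO-acyl), C4 (CHCH3), C5 (quaternary C–CH3), C10; ring B = C5, C6=C7(OH), C8(=O), C9=C10.
- Enabling feature: ring B is a 4-methylcatechol in dearomatised form (C8 oxygen para to the methyl-bearing C5, C7 oxygen beside it), and C10, meta to the C8 oxygen, carries the chain C1–C3 that holds C4 over C5.
- Retrosynthetic cuts, in order: the C3–O ester bond; C4–C5 (ring A, phenol dearomatisation by a tethered silyl enol ether); C3–C4 (ethyl Grignard on an N-methoxy-N-methylamide); C1–C10 (aryl cuprate opening of a glycidate).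
- Forward: creosol supplies ring B as an arene, the chain C1–C4 is built on C10, ring A closes in the oxidative step, then C3 is reduced and acylated with the separately made dienoic acid, and O7 and O2 are unmasked.
- Stereochemistry: C2 from methyl (R)-glycidate; C5 and C4 from C2 during the cyclisation; C3 by hydroxyl-directed hydride delivery from C2–OH; the side-chain centre from (S)-2-methylbutan-1-ol, and both E double bonds from a Horner–Wadsworth–Emmons reaction.

Key step: step 9

Assumption: (S)-2-methylbutanal keeps its configuration when kept cold in solution and used at once. Abbreviations: TBS = tert-butyldimethylsilyl, TIPS = triisopropylsilyl, TES = triethylsilyl.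

**Route**

Step 1
Reactants: 1 creosol (2-methoxy-4-methylphenol)
Product: 2 tert-butyl(2-methoxy-4-methylphenoxy)dimethylsilane
Conditions: TBSCl, imidazole, DMF, rt
Reagents that add atoms: tert-butyldimethylsilyl chloride, CC(C)(C)[Si](C)(C)Cl
Why: O-silylation of a phenol under imidazole conditions should give an aryl silyl ether that tolerates Grignard and amide chemistry, can later be cleaved at the aryl oxygen alone, and shields the neighbouring ring position in the bromination.

Step 2
Reactants: 2 tert-butyl(2-methoxy-4-methylphenoxy)dimethylsilane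
Product: 3 (5-bromo-2-methoxy-4-methylphenoxy)(tert-butyl)dimethylsilane
Conditions: NBS, MeCN, 0 °C to rt, dark
Reagents that add atoms: N-bromosuccinimide, O=C1CCC(=O)N1Br
Why: electrophilic aromatic bromination should go para to the methoxy group and ortho to the methyl group (the site taken in 3,4-dialkoxytoluenes), because the other open positions are either flanked on both sides or lie next to the bulky silyloxy group.

Step 3
Reactants: 3 (5-bromo-2-methoxy-4-methylphenoxy)(tert-butyl)dimethylsilane; 4 methyl (R)-glycidate (methyl (2R)-oxirane-2-carboxylate)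
Product: 6 methyl (2R)-3-[5-(TBS-oxy)-4-methoxy-2-methylphenyl]-2-hydroxypropanoate, via aryl Grignard reagent 5 (not isolated)
Conditions: Mg, THF, 50 °C; then CuI (10 mol %), 4, THF, −40 to −20 °C
Reagents that add atoms: none
Why: copper-catalysed SN2 opening of the epoxide at its CH2 carbon by an aryl Grignard reagent is faster than addition to the ester at low temperature and forms the C1–C10 bond, while the C2 stereocentre of the glycidate is untouched and is carried over as (R).

Step 4
Reactants: 6 methyl (2R)-3-[5-(TBS-oxy)-4-methoxy-2-methylphenyl]-2-hydroxypropanoate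
Product: 7 methyl (2R)-2-(TBS-oxy)-3-[5-(TBS-oxy)-4-methoxy-2-methylphenyl]propanoate
Conditions: TBSCl, imidazole, DMF, rt
Reagents that add atoms: tert-butyldimethylsilyl chloride, CC(C)(C)[Si](C)(C)Cl
Why: silylation of the secondary α-hydroxy ester without strong base should not epimerise C2 and turns the C2 oxygen into a bulky, poorly nucleophilic ether for the later oxidation.

Step 5
Reactants: 7 methyl (2R)-2-(TBS-oxy)-3-[5-(TBS-oxy)-4-methoxy-2-methylphenyl]propanoate
Product: 8 (2R)-2-(TBS-oxy)-3-[5-(TBS-oxy)-4-methoxy-2-methylphenyl]-N-methoxy-N-methylpropanamide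
Conditions: MeNHOMe·HCl, i-PrMgCl, THF, −20 to 0 °C
Reagents that add atoms: N,O-dimethylhydroxylamine hydrochloride, CNOC.Cl
Why: aminolysis of the ester by the chloromagnesium amide of N,O-dimethylhydroxylamine (Weinreb amide formation) runs at low temperature without enolising the α-silyloxy centre.

Step 6
Reactants: 8 (2R)-2-(TBS-oxy)-3-[5-(TBS-oxy)-4-methoxy-2-methylphenyl]-N-methoxy-N-methylpropanamide
Product: 9 (2R)-2-(TBS-oxy)-1-[5-(TBS-oxy)-4-methoxy-2-methylphenyl]pentan-3-one
Conditions: EtMgBr, THF, 0 °C; aqueous NH4Cl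
Reagents that add atoms: ethylmagnesium bromide, CC[Mg]Br
Why: Weinreb ketone synthesis, in which the chelated tetrahedral adduct persists until work-up so that the ethyl ketone (C3–C4 bond) forms without over-addition or loss of the C2 configuration.

Step 7
Reactants: 9 (2R)-2-(TBS-oxy)-1-[5-(TBS-oxy)-4-methoxy-2-methylphenyl]pentan-3-one
Product: 11 tert-butyl{2-methoxy-4-methyl-5-[(2R,3Z)-2-(TBS-oxy)-3-(TIPS-oxy)pent-3-en-1-yl]phenoxy}dimethylsilane, via lithium enolate 10 (not isolated)
Conditions: LiN(SiMe3)2, THF, −78 °C; then TIPSOTf, −78 to 0 °C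
Reagents that add atoms: triisopropylsilyl trifluoromethanesulfonate, CC(C)[Si](OS(=O)(=O)C(F)(F)F)(C(C)C)C(C)C
Why: kinetic deprotonation by the hindered amide should take a proton of the ethyl CH2 in preference to the shielded α-silyloxy methine and give the Z enolate, which the silyl triflate traps on oxygen (enol silylation) without touching C2.

Step 8
Reactants: 11 tert-butyl{2-methoxy-4-methyl-5-[(2R,3Z)-2-(TBS-oxy)-3-(TIPS-oxy)pent-3-en-1-yl]phenoxy}dimethylsilane
Product: 12 2-methoxy-4-methyl-5-[(2R,3Z)-2-(TBS-oxy)-3-(TIPS-oxy)pent-3-en-1-yl]phenol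
Conditions: K2CO3 (0.2 equiv), MeOH–THF, 0 °C
Reagents that add atoms: none
Why: base-catalysed methanolysis (selective phenolic desilylation) should cleave the aryl silyl ether, with its exposed silicon and phenoxide leaving group, well before the shielded triisopropylsilyl enol ether or the secondary alkyl silyl ether.

Step 9
Reactants: 12 2-methoxy-4-methyl-5-[(2R,3Z)-2-(TBS-oxy)-3-(TIPS-oxy)pent-3-en-1-yl]phenol
Product: 14 (4aR,5R,7R)-7-(TBS-oxy)-3-methoxy-4a,5-dimethyl-4a,5,7,8-tetrahydronaphthalene-2,6-dione (ring locants 2R,4R,5R: C2–OTBS, C3 ketone, C7–OMe, C8 dienone), via aryloxyiodane 13 (not isolated)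
Conditions: PhI(OAc)2 (1.1 equiv), (CF3)2CHOH–CH2Cl2 (4:1), −20 to 0 °C; aqueous NaHCO3
Reagents that add atoms: none
Why: Proposed new method: the phenol exchanges an acetate ligand at trivalent iodine to give aryloxyiodane 13, loss of PhI and acetate in the ionising solvent leaves a phenoxonium ion whose charge is greatest at C5 (para to oxygen and tertiary through its methyl group), the enol ether carbon C4 adds there, and acetate takes the silyl group from the resulting silyloxocarbenium ion to leave the C3 ketone. The closest known reaction type is the trivalent-iodine dearomatisation of para-alkylphenols and 2-alkoxyarenols by allylsilanes and silyl enol ethers, tethered ones included; what has not been shown is a meta tether closing a fused ring onto a methyl-bearing para carbon. Ring A closes in the 6-(enolendo)-exo mode, a cation–olefin addition through a chair-like six-membered transition state. C5 is controlled by C2: the C2 silyloxy group stands pseudo-axial to avoid allylic strain with the C3 silyloxy group (it has no 1,3-diaxial partner because C4 and C10 are trigonal), so C4 bonds to the arene face that places C5–CH3 trans to C2–O; C4 is controlled by the Z enol geometry, which puts its methyl group equatorial and cis to C5–CH3, the arrangement also favoured at equilibrium next to the ketone. The step needs attack at C5 instead of the free ortho carbon C9 (which would rearomatise) and no capture by oxygen nucleophiles; the larger cationic character at the methyl-substituted para carbon, the non-nucleophilic fluoroalcohol, the bulky silyl group on the C2 oxygen and the inability of the tether to reach C7 are relied on for this.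

Step 10
Reactants: 14 (4aR,5R,7R)-7-(TBS-oxy)-3-methoxy-4a,5-dimethyl-4a,5,7,8-tetrahydronaphthalene-2,6-dione
Product: 15 (4aR,5R,7R)-7-hydroxy-3-methoxy-4a,5-dimethyl-4a,5,7,8-tetrahydronaphthalene-2,6-dione
Conditions: HF·pyridine, pyridine–THF, 0 °C to rt
Reagents that add atoms: none
Why: fluoride-mediated desilylation in a pyridine-buffered medium should free the C2 hydroxyl without base, so that neither the α-ketol nor the C4 centre is epimerised.

Step 11
Reactants: 15 (4aR,5R,7R)-7-hydroxy-3-methoxy-4a,5-dimethyl-4a,5,7,8-tetrahydronaphthalene-2,6-dione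
Product: 16 (4aS,5R,6R,7R)-6,7-dihydroxy-3-methoxy-4a,5-dimethyl-5,6,7,8-tetrahydronaphthalen-2(4aH)-one (trans-2,3-diol)
Conditions: Me4NBH(OAc)3, MeCN–AcOH (1:1), −25 °C
Reagents that add atoms: none
Why: hydroxyl-directed reduction (Evans–Saksena type) in which the C2 hydroxyl exchanges an acetate on boron and hydride is delivered within the complex to the face of the C3 carbonyl syn to C2–O, setting the C3 oxygen trans to the C2 oxygen, while the dienone carbonyl, which has no such neighbour, should not be reduced.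

Step 12
Reactants: 16 (4aS,5R,6R,7R)-6,7-dihydroxy-3-methoxy-4a,5-dimethyl-5,6,7,8-tetrahydronaphthalen-2(4aH)-one
Product: 17 (4aS,5R,6R,7R)-6-hydroxy-3-methoxy-4a,5-dimethyl-7-(TES-oxy)-5,6,7,8-tetrahydronaphthalen-2(4aH)-one
Conditions: Et3SiCl (1.05 equiv), imidazole, CH2Cl2, −40 °C
Reagents that add atoms: chlorotriethylsilane, CC[Si](Cl)(CC)CC
Why: selective silylation of the less hindered of two secondary alcohols, since the C3 hydroxyl is flanked by C4–CH3 and lies syn-axial to C5–CH3 while the C2 hydroxyl has a CH2 neighbour.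

Step 13
Reactants: 18 (S)-2-methylbutan-1-ol
Product: 19 (S)-2-methylbutanal
Conditions: TEMPO (1 mol %), KBr (10 mol %), NaOCl (1.1 equiv), NaHCO3 buffer, CH2Cl2–H2O, 0 °C; dried CH2Cl2 solution used at once
Reagents that add atoms: none
Why: TEMPO-catalysed hypochlorite oxidation (Anelli oxidation) stops at the aldehyde and, run cold in a buffered two-phase system, should not enolise the α-stereocentre.

Step 14
Reactants: 19 (S)-2-methylbutanal
Product: 20 ethyl (2E,4E,6S)-6-methylocta-2,4-dienoate
Conditions: (EtO)2P(O)CH2CH=CHCO2Et, LiN(SiMe3)2, THF, −78 °C; then 19, −78 to 0 °C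
Reagents that add atoms: triethyl 4-phosphonocrotonate, CCOC(=O)/C=C/CP(=O)(OCC)OCC
Why: vinylogous Horner–Wadsworth–Emmons olefination with the lithiated phosphonate should form the new double bond E and keep the existing one E, and the fast low-temperature addition leaves the aldehyde α-centre intact.

Step 15
Reactants: 20 ethyl (2E,4E,6S)-6-methylocta-2,4-dienoate
Product: 21 (2E,4E,6S)-6-methylocta-2,4-dienoic acid
Conditions: LiOH, THF–MeOH–H2O, rt; then 1 M HCl to pH 3
Reagents that add atoms: lithium hydroxide, [Li+].[OH-]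
Why: saponification of the ethyl ester at room temperature does not affect the diene geometry or the remote stereocentre.

Step 16
Reactants: 21 (2E,4E,6S)-6-methylocta-2,4-dienoic acid; 17 (4aS,5R,6R,7R)-6-hydroxy-3-methoxy-4a,5-dimethyl-7-(TES-oxy)-5,6,7,8-tetrahydronaphthalen-2(4aH)-one
Product: 23 (1R,2R,3R,8aS)-7-methoxy-1,8a-dimethyl-6-oxo-3-(TES-oxy)-1,2,3,4,6,8a-hexahydronaphthalen-2-yl (2E,4E,6S)-6-methylocta-2,4-dienoate, via mixed anhydride 22 (not isolated)
Conditions: 2,4,6-Cl3C6H2COCl, Et3N, toluene, rt; then 17, DMAP, toluene, rt to 40 °C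
Reagents that add atoms: none
Why: Yamaguchi esterification, in which DMAP converts the mixed anhydride into an acylpyridinium ion reactive enough to acylate the hindered C3 hydroxyl, the only free hydroxyl of 17, without touching a stereocentre.

Step 17
Reactants: 23 (1R,2R,3R,8aS)-7-methoxy-1,8a-dimethyl-6-oxo-3-(TES-oxy)-1,2,3,4,6,8a-hexahydronaphthalen-2-yl (2E,4E,6S)-6-methylocta-2,4-dienoate
Product: 24 (1R,2R,3R,8aS)-7-hydroxy-1,8a-dimethyl-6-oxo-3-(TES-oxy)-1,2,3,4,6,8a-hexahydronaphthalen-2-yl (2E,4E,6S)-6-methylocta-2,4-dienoate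
Conditions: BCl3 (3 equiv), CH2Cl2, −78 °C; aqueous NaHCO3
Reagents that add atoms: none
Why: chelation-assisted O-demethylation, in which BCl3 bridges the C8 carbonyl and the C7 methoxy oxygen, chloride removes the methyl group as chloromethane and hydrolysis of the boron enolate gives the diosphenol, while the ester and the silyl ether should persist at −78 °C (any material that loses the silyl group here is already the target).

Step 18
Reactants: 24 (1R,2R,3R,8aS)-7-hydroxy-1,8a-dimethyl-6-oxo-3-(TES-oxy)-1,2,3,4,6,8a-hexahydronaphthalen-2-yl (2E,4E,6S)-6-methylocta-2,4-dienoate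
Product: 25 Septeremophilane G, (1R,2R,3R,8aS)-3,7-dihydroxy-1,8a-dimethyl-6-oxo-1,2,3,4,6,8a-hexahydronaphthalen-2-yl (2E,4E,6S)-6-methylocta-2,4-dienoate
Conditions: HF·pyridine, pyridine–THF, 0 °C
Reagents that add atoms: none
Why: fluoride cleavage of the triethylsilyl ether under buffered conditions releases the C2 hydroxyl without disturbing the ester, the diosphenol or any stereocentre.

**Compound list**

1 | creosol (2-methoxy-4-methylphenol) | Cc1ccc(O)c(OC)c1 | starting material
2 | tert-butyl(2-methoxy-4-methylphenoxy)dimethylsilane | Cc1ccc(O[Si](C)(C)C(C)(C)C)c(OC)c1 | intermediate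
3 | (5-bromo-2-methoxy-4-methylphenoxy)(tert-butyl)dimethylsilane | Cc1cc(OC)c(O[Si](C)(C)C(C)(C)C)cc1Br | intermediate
4 | methyl (R)-glycidate | COC(=O)[C@H]1CO1 | starting material
5 | [5-(TBS-oxy)-4-methoxy-2-methylphenyl]magnesium bromide | Cc1cc(OC)c(O[Si](C)(C)C(C)(C)C)cc1[Mg]Br | intermediate (not isolated)
6 | methyl (2R)-3-[5-(TBS-oxy)-4-methoxy-2-methylphenyl]-2-hydroxypropanoate | COC(=O)[C@H](O)Cc1cc(O[Si](C)(C)C(C)(C)C)c(OC)cc1C | intermediate
7 | methyl (2R)-2-(TBS-oxy)-3-[5-(TBS-oxy)-4-methoxy-2-methylphenyl]propanoate | COC(=O)[C@H](O[Si](C)(C)C(C)(C)C)Cc1cc(O[Si](C)(C)C(C)(C)C)c(OC)cc1C | intermediate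
8 | (2R)-2-(TBS-oxy)-3-[5-(TBS-oxy)-4-methoxy-2-methylphenyl]-N-methoxy-N-methylpropanamide | CON(C)C(=O)[C@H](O[Si](C)(C)C(C)(C)C)Cc1cc(O[Si](C)(C)C(C)(C)C)c(OC)cc1C | intermediate
9 | (2R)-2-(TBS-oxy)-1-[5-(TBS-oxy)-4-methoxy-2-methylphenyl]pentan-3-one | CCC(=O)[C@H](O[Si](C)(C)C(C)(C)C)Cc1cc(O[Si](C)(C)C(C)(C)C)c(OC)cc1C | intermediate
10 | lithium (2Z,4R)-4-(TBS-oxy)-5-[5-(TBS-oxy)-4-methoxy-2-methylphenyl]pent-2-en-3-olate | [Li+].C/C=C(\[O-])[C@H](O[Si](C)(C)C(C)(C)C)Cc1cc(O[Si](C)(C)C(C)(C)C)c(OC)cc1C | intermediate (not isolated)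
11 | tert-butyl{2-methoxy-4-methyl-5-[(2R,3Z)-2-(TBS-oxy)-3-(TIPS-oxy)pent-3-en-1-yl]phenoxy}dimethylsilane | C/C=C(\O[Si](C(C)C)(C(C)C)C(C)C)[C@H](O[Si](C)(C)C(C)(C)C)Cc1cc(O[Si](C)(C)C(C)(C)C)c(OC)cc1C | intermediate
12 | 2-methoxy-4-methyl-5-[(2R,3Z)-2-(TBS-oxy)-3-(TIPS-oxy)pent-3-en-1-yl]phenol | C/C=C(\O[Si](C(C)C)(C(C)C)C(C)C)[C@H](O[Si](C)(C)C(C)(C)C)Cc1cc(O)c(OC)cc1C | intermediate
13 | acetoxy(phenyl)iodine aryl oxide of phenol 12 | C/C=C(\O[Si](C(C)C)(C(C)C)C(C)C)[C@H](O[Si](C)(C)C(C)(C)C)Cc1cc(OI(OC(C)=O)c2ccccc2)c(OC)cc1C | intermediate (not isolated)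
14 | (4aR,5R,7R)-7-(TBS-oxy)-3-methoxy-4a,5-dimethyl-4a,5,7,8-tetrahydronaphthalene-2,6-dione | C[C@H]1C(=O)[C@H](O[Si](C)(C)C(C)(C)C)CC2=CC(=O)C(OC)=C[C@]12C | intermediate
15 | (4aR,5R,7R)-7-hydroxy-3-methoxy-4a,5-dimethyl-4a,5,7,8-tetrahydronaphthalene-2,6-dione | C[C@H]1C(=O)[C@H](O)CC2=CC(=O)C(OC)=C[C@]12C | intermediate
16 | (4aS,5R,6R,7R)-6,7-dihydroxy-3-methoxy-4a,5-dimethyl-5,6,7,8-tetrahydronaphthalen-2(4aH)-one | O[C@H]1[C@H](O)CC2=CC(=O)C(OC)=C[C@]2(C)[C@H]1C | intermediate
17 | (4aS,5R,6R,7R)-6-hydroxy-3-methoxy-4a,5-dimethyl-7-(TES-oxy)-5,6,7,8-tetrahydronaphthalen-2(4aH)-one | O[C@H]1[C@H](O[Si](CC)(CC)CC)CC2=CC(=O)C(OC)=C[C@]2(C)[C@H]1C | intermediate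
18 | (S)-2-methylbutan-1-ol | CC[C@H](C)CO | starting material
19 | (S)-2-methylbutanal | CC[C@H](C)C=O | intermediate
20 | ethyl (2E,4E,6S)-6-methylocta-2,4-dienoate | CC[C@H](C)/C=C/C=C/C(=O)OCC | intermediate
21 | (2E,4E,6S)-6-methylocta-2,4-dienoic acid | CC[C@H](C)/C=C/C=C/C(=O)O | intermediate
22 | (2E,4E,6S)-6-methylocta-2,4-dienoic 2,4,6-trichlorobenzoic anhydride | CC[C@H](C)/C=C/C=C/C(=O)OC(=O)c1c(Cl)cc(Cl)cc1Cl | intermediate (not isolated)
23 | (1R,2R,3R,8aS)-7-methoxy-1,8a-dimethyl-6-oxo-3-(TES-oxy)-1,2,3,4,6,8a-hexahydronaphthalen-2-yl (2E,4E,6S)-6-methylocta-2,4-dienoate | CC[C@H](C)/C=C/C=C/C(=O)O[C@H]1[C@H](O[Si](CC)(CC)CC)CC2=CC(=O)C(OC)=C[C@]2(C)[C@H]1C | intermediate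
24 | (1R,2R,3R,8aS)-7-hydroxy-1,8a-dimethyl-6-oxo-3-(TES-oxy)-1,2,3,4,6,8a-hexahydronaphthalen-2-yl (2E,4E,6S)-6-methylocta-2,4-dienoate | CC[C@H](C)/C=C/C=C/C(=O)O[C@H]1[C@H](O[Si](CC)(CC)CC)CC2=CC(=O)C(O)=C[C@]2(C)[C@H]1C | intermediate
25 | Septeremophilane G | CC[C@H](C)/C=C/C=C/C(=O)O[C@H]1[C@H](O)CC2=CC(=O)C(O)=C[C@]2(C)[C@H]1C | target

**Step count and risks**

Total steps: 18. Longest linear sequence: 15 steps (steps 1–12 and 16–18, from creosol); the acid 21 is made in three steps (13–15) and joined in step 16.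

Steps most likely to fail:

Step 9. What may go wrong: addition of the enol carbon at the unsubstituted ortho carbon C9 followed by rearomatisation, oxidation or protodesilylation of the enol ether before the phenol is engaged, or poor discrimination between the two faces of C5.

Step 16. What may go wrong: acylation too slow at the axial C3 hydroxyl, which is flanked on both sides and syn-axial to C5–CH3, so that silyl migration from O2 or isomerisation of the activated dienoyl unit takes over. The fallback attaches a small acyl unit first and builds the diene on the ring. It sets out from alcohol 17 and aldehyde 19: DCC-mediated acylation of 17 with diethylphosphonoacetic acid should give the phosphonoacetate ester F1. Separately, aldehyde 19 and Ph3P=CHCHO in toluene (Wittig reaction) should give (2E,4S)-4-methylhex-2-enal F2. A Horner–Wadsworth–Emmons reaction of F1 with F2 under LiCl and DBU in MeCN (Masamune–Roush conditions) would form the 2E double bond and rejoin the route at ester 23.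

Step 17. What may go wrong: attack of the Lewis acid on the dienoate ester or the silyl ether, with loss of the acyl group, before demethylation is complete. The fallback moves the demethylation ahead of the esterification. It sets out from diol 16: BCl3 in CH2Cl2 at −78 °C should give the 2,3,7-trihydroxy dienone F3. TBSCl (2.2 equiv) and imidazole should silylate the acidic enol hydroxyl and the C2 hydroxyl, leaving the hindered C3 hydroxyl free, to give the bis-silyl ether F4. Yamaguchi esterification with acid 21 would give the ester F5, and HF·pyridine would remove both silyl groups, arriving directly at the target 25.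

Further compounds
F1 | step 16 | (1R,2R,3R,8aS)-7-methoxy-1,8a-dimethyl-6-oxo-3-(TES-oxy)-1,2,3,4,6,8a-hexahydronaphthalen-2-yl 2-(diethoxyphosphoryl)acetate | CCOP(=O)(OCC)CC(=O)O[C@H]1[C@H](O[Si](CC)(CC)CC)CC2=CC(=O)C(OC)=C[C@]2(C)[C@H]1C
F2 | step 16 | (2E,4S)-4-methylhex-2-enal | CC[C@H](C)/C=C/C=O
F3 | step 17 | (4aS,5R,6R,7R)-3,6,7-trihydroxy-4a,5-dimethyl-5,6,7,8-tetrahydronaphthalen-2(4aH)-one | O[C@H]1[C@H](O)CC2=CC(=O)C(O)=C[C@]2(C)[C@H]1C
F4 | step 17 | (4aS,5R,6R,7R)-6-hydroxy-4a,5-dimethyl-3,7-bis(TBS-oxy)-5,6,7,8-tetrahydronaphthalen-2(4aH)-one | O[C@H]1[C@H](O[Si](C)(C)C(C)(C)C)CC2=CC(=O)C(O[Si](C)(C)C(C)(C)C)=C[C@]2(C)[C@H]1C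
F5 | step 17 | (1R,2R,3R,8aS)-1,8a-dimethyl-6-oxo-3,7-bis(TBS-oxy)-1,2,3,4,6,8a-hexahydronaphthalen-2-yl (2E,4E,6S)-6-methylocta-2,4-dienoate | CC[C@H](C)/C=C/C=C/C(=O)O[C@H]1[C@H](O[Si](C)(C)C(C)(C)C)CC2=CC(=O)C(O[Si](C)(C)C(C)(C)C)=C[C@]2(C)[C@H]1C
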